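## Structural features

The target joins two units through one ether oxygen: an 8-methoxy-2H-chromen-2-one (coumarin) oxygenated at its C7, and a ten-carbon side chain. Numbered from the aryloxy end, the chain has C1 (ArOCH2), an oxirane made of C2 (CH) and C3 (quaternary, bearing the methyl group) with C1 and C4 trans, C4 (CH2), and an α-methylene-γ-butyrolactone in which C5 is CH–O, C6 the ring CH2, C7 the C(=CH2) carbon and C8 the carbonyl. There are three stereocentres. C2 and C3 are adjacent and both R, so one epoxidation of an E alkene sets them together. C5 is S and is insulated from C3 by the C4 methylene, so neither element can usefully control the other. The fragile groups are the exocyclic enoate (a Michael acceptor for phosphines, alkoxides and phenoxides), the trisubstituted epoxide (opened or rearranged by Brønsted and Lewis acids and by halide), and the coumarin lactone (hydroxide). The real difficulty is C5: a secondary carbinol carbon with two nearly identical three-carbon arms that must become an epoxy ether on one side and a methylene lactone on the other, in an order that never puts the epoxide in acid. The key step uses the fact that C5 carries a CH2–C(sp2) unit on each side (C4–C3 and C6–C7): C3 and C7 can both be internal alkyne carbons of a hepta-1,6-diyn-4-ol, and a silicon cap on the C7 arm lets methyl and hydroxymethyl be added to the C3 arm alone.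

## Logic of the disconnections

**15 to 13 and 14.** The C1–O(aryl) bond is cut. It is the only link between the aromatic bicycle and the chiral chain, and 14 is available as such. The cut removes ten carbons and leaves a C10 fragment holding all three stereocentres. The forward step must etherify a primary carbon next to an epoxide under neutral conditions, without opening the oxirane and without adding a nucleophile to the enoate.

**13 to 12.** Both C–O bonds of the oxirane (C2–O and C3–O) are cut. The primary hydroxyl at C1 is the directing group for a titanium–tartrate epoxidation, which sets C2 and C3 by reagent control, independently of C5. This removes two stereocentres. It demands an E alkene, the D-(−)-tartrate, and an oxidant that ignores the electron-poor exocyclic alkene.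

**12 to 11.** The O5–C8 and C7–C8 bonds are cut, which removes C8 as carbon monoxide and opens the lactone to a homopropargylic alcohol. The closure is atom-economic, but its catalytic cycle turns over through hydrogen chloride, so it is placed before the epoxide exists. The gain is an acyclic diol with a terminal alkyne. The forward step must close only through the C5 oxygen (five-membered ring) and leave the primary allylic hydroxyl alone.

**11 to 10.** The Si–O bond at C5 and the Si–C(sp) bond are restored. Both caps are chosen to leave together with fluoride, so the protection costs one step. The demand is only that the allylic alcohol tolerates fluoride.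

**10 to 7, through 8 and 9.** The C3–CH3 and C2–C1 bonds are cut, which turns the E trisubstituted allylic alcohol back into a terminal alkyne. This is the strategic simplification: both arms of C5 become propargyl groups, told apart only by silicon. The forward step must add methyl and the metal syn, put methyl on C3, and not touch the capped alkyne.

**7 to 6.** The O–Si bond is cut. The ether keeps the C5 oxygen from binding aluminium in the carbometalation. Silylation of a secondary alcohol is routine.

**6 to 4, through 5.** The C–C bond between the acetylene carbon and the former chloromethyl carbon is cut. The chlorohydrin closes to an epoxide in the flask and the epoxide is opened at its CH2 carbon, so C5 is never a reacting centre. The alkyne cap must survive alkoxide and acetylide in DMSO; for that reason it is triisopropylsilyl and not a smaller silyl group.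

**4 to 1 and 2, through 3.** The C–C bond between the epoxide CH2 of 1 and the alkyne carbon of 2 is cut. The silyl-capped arm is attached first, at the epoxide carbon, and the free arm second, at the chlorine-bearing carbon. With this order the S enantiomer of 1 leads to the C5 configuration of 15.

## Other disconnections considered

**Alternative 1:** The lactone is cut at C6–C7 and at the O5–C8 acyl bond, which leads to diepoxide A1 and a phosphonoacetate anion. Forward, the sodium salt of triethyl phosphonoacetate (from NaH) would attack the unsubstituted carbon C6 of the terminal oxirane of A1. The C5 alkoxide would close on the ester to give the α-phosphono lactone A2 as both C7 epimers, and an olefination with formaldehyde would then erase that centre and give 15.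
- In its favour: the ring forms under basic conditions that leave the trisubstituted oxirane alone, and no CO pressure is needed. The exocyclic alkene appears only in the last step. On that point the alternative is better than the chosen plan, in which the enoate of 12 must survive two more steps.
- Against it: A1 already holds all three stereocentres, two oxiranes and the coumarin. Its terminal oxirane must be made with defined configuration on that loaded chain, which costs more steps than the two alkynylations of 1. The γ-alkoxide formed on ring opening can attack phosphorus instead of the ester carbonyl, which leads to a cyclopropane ester. The stabilised carbanion also has a second electrophile in the coumarin C3=C4 bond.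
- Comparison: structurally the plans are equal in taking C5 from an epoxide-derived carbinol. Mechanistically the alternative is an SN2 opening followed by acyl substitution, simple but slow for a stabilised anion, against a fast stereospecific carbometalation. In steps after the key step it is equal or slightly better (two), but the route to A1 makes it longer overall.

**Alternative 2:** The coumarin is cut at its own C4–C4a bond, which leads to aryl propiolate A3, a 1,2,3-trioxygenated benzene that already carries the complete side chain and lactone. Forward, Ph3PAuCl and AgSbF6 would give a cationic monovalent gold species that activates the alkyne. The arene carbon ortho to the ester oxygen and para to the allyloxy group would attack 6-endo-dig and close the pyranone ring, giving diene lactone A4. By the sequence rule A4 is R at the lactone carbon, with the same spatial arrangement as C5 of 15. Epoxidation of its trisubstituted alkene would finish the synthesis.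
- In its favour: the step is ring-forming, atom-economic and neutral, and only one ortho position is free, so the regiochemistry is fixed. It closes a ring, which the chosen key step does not; on that count it is better, although the chosen plan buys that ring ready-made in 14. As in the chosen plan, no epoxide is present when the lactone is in place; the two are equal there.
- Against it: A4 has no hydroxyl, so C2 and C3 would have to come from an undirected, reagent-controlled epoxidation (a ketone-catalysed dioxirane at basic pH) next to two lactones. That is less dependable than the titanium–tartrate reaction. The electron-rich allyl aryl ether can ionise under Lewis-acidic gold or silver. A3 also needs a mono-ester and a mono-ether set on neighbouring oxygens of the arene.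
- Comparison: the mechanism is a clean π-activation and arylation, but the structure gives up the allylic alcohol that makes the epoxide reliable, and the route is longer.

**Alternative 3:** The ring oxygen is removed by cutting O5–C5 and O5–C8, which contracts the lactone to cyclobutanone A5. Forward, H2O2 (aqueous NaOH, or in 1,1,1,3,3,3-hexafluoropropan-2-ol) would add to the strained carbonyl, and the more substituted carbon C5 would migrate to oxygen with retention to give the saturated lactone A6.
- In its favour: the step is metal-free, regiospecific and stereospecific, and the peroxide prefers the strained ketone to the trisubstituted alkene. C5 is transmitted without loss, which makes it the equal of the chosen plan, where C5 is never a reacting centre.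
- Against it: A6 has no exocyclic methylene. Two or three enolate operations are needed before desilylation, epoxidation and etherification can follow. A5 is an α-branched cyclobutanone whose stereocentre can enolise in the aqueous NaOH variant, and its enantioselective preparation has no source as simple as 1.
- Comparison: the mechanism (Criegee migration) is at least as dependable as the carbometalation, but the structure after the key step is further from 15 and the step count is clearly higher.

Key step: step 4

**Remarks on the chemistry.**
- C5 keeps one spatial arrangement from 1 to 15. Its descriptor alternates (S in 4 and 5, R in 6 to 10, S in 11, R in 12, S in 13 and 15) only because the ranking of its two carbon arms changes. The silyl-capped diyne and the allylic alcohol that lead to (5S)-15 are therefore R, not S, and the same holds for the diene lactone A4.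
- The alkyne cap is triisopropylsilyl because a trimethylsilyl cap would not be expected to survive alkoxide and acetylide in DMSO, and would be more open to carbometalation.
- Compounds 1, 2 and 14 are assumed to be purchasable.

## Route

Step 1
Reactants: 1 (S)-epichlorohydrin; 2 ethynyltriisopropylsilane
Product: 4 (2S)-1-chloro-5-(triisopropylsilyl)pent-4-yn-2-ol, via lithium (triisopropylsilyl)acetylide 3 (not isolated)
Conditions: n-BuLi, THF, −78 °C; BF3·OEt2; then 1, −78 °C
Reagents that add atoms: none
Why: Yamaguchi–Hirao alkynylation: the BF3-activated epoxide is opened by the lithium acetylide at its unsubstituted CH2 carbon (SN2), and the C–Cl bond does not react at −78 °C. The stereocentre of 1 is not a reacting carbon and is carried over unchanged.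

Step 2
Reactants: 4 (2S)-1-chloro-5-(triisopropylsilyl)pent-4-yn-2-ol
Product: 6 (4R)-1-(triisopropylsilyl)hepta-1,6-diyn-4-ol, via (2S)-2-[3-(triisopropylsilyl)prop-2-yn-1-yl]oxirane 5 (not isolated)
Conditions: LiC≡CH·H2NCH2CH2NH2 (3 equiv), DMSO, 0 °C to rt
Reagents that add atoms: lithium acetylide–ethylenediamine complex, [Li]C#C.NCCN
Why: One-flask halohydrin closure and epoxide alkynylation: one equivalent of acetylide deprotonates 4, the alkoxide closes to 5 by intramolecular SN2, and a second equivalent opens 5 at its CH2 carbon. The carbinol carbon never reacts (direct displacement of chloride would give the same product), and the hindered C–Si(i-Pr)3 bond should resist the basic medium.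

Step 3
Reactants: 6 (4R)-1-(triisopropylsilyl)hepta-1,6-diyn-4-ol
Product: 7 (4R)-4-[(tert-butyldimethylsilyl)oxy]-1-(triisopropylsilyl)hepta-1,6-diyne
Conditions: TBSCl, imidazole, DMF, rt
Reagents that add atoms: tert-butyldimethylsilyl chloride, CC(C)(C)[Si](C)(C)Cl
Why: Imidazole-promoted silylation of a secondary alcohol; the terminal alkyne and the C-silyl group are inert. The ether keeps the C5 oxygen from binding aluminium in step 4.

Step 4
Reactants: 7 (4R)-4-[(tert-butyldimethylsilyl)oxy]-1-(triisopropylsilyl)hepta-1,6-diyne
Product: 10 (2E,5R)-5-[(tert-butyldimethylsilyl)oxy]-3-methyl-8-(triisopropylsilyl)oct-2-en-7-yn-1-ol, via (E)-alkenyldimethylalane 8 (not isolated), via lithium butyl(alkenyl)dimethylalanate 9 (not isolated)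
Conditions: AlMe3 (2.5 equiv), Cp2ZrCl2 (25 mol %), CH2Cl2, 0 °C to rt; volatiles removed; n-BuLi, THF–hexane, −78 to 0 °C; (CH2O)n, 0 °C to rt; aq. KNaC4H4O6
Reagents that add atoms: trimethylaluminium, C[Al](C)C; paraformaldehyde (reacts as formaldehyde), C=O
Why: This is a Negishi zirconium-catalysed carboalumination followed by hydroxymethylation of the alanate, a known way from terminal alkynes to (E)-3-methylalk-2-en-1-ols. AlMe3 and Cp2ZrCl2 form a methylzirconocene–chloroaluminate pair that adds Me–Zr syn across the free triple bond through a four-centre transition state, with methyl on the internal carbon C3 and the metal on the terminal carbon C2; exchange of zirconium for aluminium gives 8 and returns the catalyst. n-BuLi turns 8 into the more nucleophilic alanate 9, whose alkenyl group adds to monomeric formaldehyde with retention, so the new C2–C1 bond is cis to the new C3–CH3 bond and the alkene is E. No ring is closed and no stereocentre is created; C5 is a spectator. The step needs chemoselection between two alkynes, regioselection for methyl on C3, and syn stereospecificity. The triisopropylsilyl cap secures the first, because the C7 alkyne is too hindered to carbometalate and has no acidic C–H; the terminal position of the free alkyne secures the second; the concerted addition secures the third. The tert-butyldimethylsilyl ether should tolerate AlMe3 and n-BuLi at these temperatures.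

Step 5
Reactants: 10 (2E,5R)-5-[(tert-butyldimethylsilyl)oxy]-3-methyl-8-(triisopropylsilyl)oct-2-en-7-yn-1-ol
Product: 11 (2E,5S)-3-methyloct-2-en-7-yne-1,5-diol
Conditions: Bu4NF (3 equiv), THF, 0 °C to rt
Reagents that add atoms: none
Why: Fluoride-mediated desilylation cleaves the Si–O bond at C5 and the Si–C(sp) bond in one operation; the allylic alcohol and the alkene are inert. The descriptor becomes S only because the uncapped alkyne arm now ranks below the alkenyl arm.

Step 6
Reactants: 11 (2E,5S)-3-methyloct-2-en-7-yne-1,5-diol
Product: 12 (5R)-5-[(2E)-4-hydroxy-2-methylbut-2-en-1-yl]-3-methylideneoxolan-2-one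
Conditions: PdCl2 (5 mol %), SnCl2 (5 mol %), PPh3 (10 mol %), CO (8 atm), MeCN, 70 °C
Reagents that add atoms: carbon monoxide, [C-]#[O+]
Why: Palladium-catalysed cyclocarbonylation of a homopropargylic alcohol: divalent palladium, the C5 hydroxyl and CO form an alkoxycarbonyl–palladium species that adds cis across the terminal alkyne in a 5-exo-dig sense (C8 to C7), and the HCl released earlier cleaves the exocyclic vinyl–palladium bond to give the α-methylene lactone and PdCl2. The primary allylic hydroxyl could only close a nine-membered ring and should stay a bystander, and no epoxide is present yet to be opened by the HCl relay. C5 is untouched.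

Step 7
Reactants: 12 (5R)-5-[(2E)-4-hydroxy-2-methylbut-2-en-1-yl]-3-methylideneoxolan-2-one
Product: 13 (5S)-5-{[(2R,3R)-3-(hydroxymethyl)-2-methyloxiran-2-yl]methyl}-3-methylideneoxolan-2-one
Conditions: Ti(Oi-Pr)4 (10 mol %), D-(−)-diethyl tartrate (12 mol %), t-BuOOH (decane), 4 Å MS, CH2Cl2, −20 °C; non-basic work-up
Reagents that add atoms: tert-butyl hydroperoxide, CC(C)(C)OO
Why: Katsuki–Sharpless asymmetric epoxidation of an E trisubstituted primary allylic alcohol: with D-(−)-diethyl tartrate, oxygen should go to the face that gives the (2R,3R) epoxide, the sense known for geraniol-type 3-methylalk-2-en-1-ols, and reagent control should override the remote C5. The exocyclic alkene is electron-poor and has no directing hydroxyl, so it should not react; the non-basic work-up protects the lactone.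

Step 8
Reactants: 13 (5S)-5-{[(2R,3R)-3-(hydroxymethyl)-2-methyloxiran-2-yl]methyl}-3-methylideneoxolan-2-one; 14 7-hydroxy-8-methoxy-2H-chromen-2-one (hydrangetin)
Product: 15 8-methoxy-7-{[(2R,3R)-3-methyl-3-{[(2S)-4-methylidene-5-oxooxolan-2-yl]methyl}oxiran-2-yl]methoxy}-2H-chromen-2-one
Conditions: PPh3, DIAD, THF, 0 °C (betaine preformed); then 13 and 14, 0 °C to rt
Reagents that add atoms: none
Why: Mitsunobu etherification: the primary alcohol is activated as an alkoxyphosphonium ion and displaced at C1 by the phenoxide of 14, which is acidic enough as a pronucleophile. C1 is not a stereocentre and neither the epoxide nor C5 takes part. Preforming the betaine keeps free phosphine away from the methylene lactone.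

## Compound list

1 | (S)-epichlorohydrin, (2S)-2-(chloromethyl)oxirane | ClC[C@@H]1CO1 | starting material
2 | ethynyltriisopropylsilane | C#C[Si](C(C)C)(C(C)C)C(C)C | starting material
3 | lithium (triisopropylsilyl)acetylide | [Li]C#C[Si](C(C)C)(C(C)C)C(C)C | intermediate
4 | (2S)-1-chloro-5-(triisopropylsilyl)pent-4-yn-2-ol | ClC[C@@H](O)CC#C[Si](C(C)C)(C(C)C)C(C)C | intermediate
5 | (2S)-2-[3-(triisopropylsilyl)prop-2-yn-1-yl]oxirane | C1O[C@H]1CC#C[Si](C(C)C)(C(C)C)C(C)C | intermediate
6 | (4R)-1-(triisopropylsilyl)hepta-1,6-diyn-4-ol | C#CC[C@@H](O)CC#C[Si](C(C)C)(C(C)C)C(C)C | intermediate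
7 | (4R)-4-[(tert-butyldimethylsilyl)oxy]-1-(triisopropylsilyl)hepta-1,6-diyne | C#CC[C@@H](O[Si](C)(C)C(C)(C)C)CC#C[Si](C(C)C)(C(C)C)C(C)C | intermediate
8 | dimethyl{(1E,4R)-4-[(tert-butyldimethylsilyl)oxy]-2-methyl-7-(triisopropylsilyl)hept-1-en-6-yn-1-yl}alane | C[Al](C)/C=C(C)/C[C@@H](O[Si](C)(C)C(C)(C)C)CC#C[Si](C(C)C)(C(C)C)C(C)C | intermediate
9 | lithium butyl(dimethyl){(1E,4R)-4-[(tert-butyldimethylsilyl)oxy]-2-methyl-7-(triisopropylsilyl)hept-1-en-6-yn-1-yl}alanate | [Li+].CCCC[Al-](C)(C)/C=C(C)/C[C@@H](O[Si](C)(C)C(C)(C)C)CC#C[Si](C(C)C)(C(C)C)C(C)C | intermediate
10 | (2E,5R)-5-[(tert-butyldimethylsilyl)oxy]-3-methyl-8-(triisopropylsilyl)oct-2-en-7-yn-1-ol | OC/C=C(C)/C[C@@H](O[Si](C)(C)C(C)(C)C)CC#C[Si](C(C)C)(C(C)C)C(C)C | intermediate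
11 | (2E,5S)-3-methyloct-2-en-7-yne-1,5-diol | OC/C=C(C)/C[C@@H](O)CC#C | intermediate
12 | (5R)-5-[(2E)-4-hydroxy-2-methylbut-2-en-1-yl]-3-methylideneoxolan-2-one | C=C1C[C@@H](C/C(C)=C/CO)OC1=O | intermediate
13 | (5S)-5-{[(2R,3R)-3-(hydroxymethyl)-2-methyloxiran-2-yl]methyl}-3-methylideneoxolan-2-one | C=C1C[C@@H](C[C@@]2(C)O[C@@H]2CO)OC1=O | intermediate
14 | 7-hydroxy-8-methoxy-2H-chromen-2-one (hydrangetin) | COc1c(O)ccc2ccc(=O)oc12 | starting material
15 | 8-methoxy-7-{[(2R,3R)-3-methyl-3-{[(2S)-4-methylidene-5-oxooxolan-2-yl]methyl}oxiran-2-yl]methoxy}-2H-chromen-2-one | C=C1C[C@@H](C[C@@]2(C)O[C@@H]2COc2ccc3ccc(=O)oc3c2OC)OC1=O | target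

## Step count and least certain steps

Total: 8 steps. Longest linear sequence: 8 steps, from 1 to 15; 14 enters in the last step.

**Step 4 (key step).** The most likely trouble is incomplete transfer of the alkenyl group to formaldehyde. Solid paraformaldehyde depolymerises slowly, the methyl and butyl groups on aluminium compete for it, and any alkenyl–aluminium bond left over is simply protonated on work-up. A small leakage of methyl to the terminal carbon is also possible. The fallback sets out from 7 and returns at 10. The carboalumination is run as before, and 8 is quenched directly with ethyl chloroformate, which needs no alanate, to give ethyl (2E,5R)-5-[(tert-butyldimethylsilyl)oxy]-3-methyl-8-(triisopropylsilyl)oct-2-en-7-ynoate F1. F1 is reduced with i-Bu2AlH in CH2Cl2 at −78 °C to 10.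

**Step 6.** The catalytic cycle passes through free HCl at 70 °C. The likely failure is acid-promoted ionisation or allylic transposition of the free trisubstituted allylic alcohol, or its competition with the C5 hydroxyl for palladium, which stalls the catalyst. The fallback sets out from 11 and returns at 12. The primary allylic hydroxyl is silylated selectively (t-BuPh2SiCl, imidazole, CH2Cl2, 0 °C) to give (2E,5S)-1-[(tert-butyldiphenylsilyl)oxy]-3-methyloct-2-en-7-yn-5-ol F2. F2 is cyclocarbonylated to (5R)-5-{(2E)-4-[(tert-butyldiphenylsilyl)oxy]-2-methylbut-2-en-1-yl}-3-methylideneoxolan-2-one F3, and the silyl ether is removed with HF·pyridine in THF to give 12.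

**Step 8.** Triphenylphosphine can add reversibly to the exocyclic enoate of 13. That would consume the reagent and could start phenoxide conjugate addition, so the etherification may stall or give adducts. The fallback sets out from 13 and returns at 15, and uses no phosphine. The primary alcohol is converted with 3-nitrobenzenesulfonyl chloride and Et3N in CH2Cl2 at 0 °C into [(2R,3R)-3-methyl-3-{[(2S)-4-methylidene-5-oxooxolan-2-yl]methyl}oxiran-2-yl]methyl 3-nitrobenzenesulfonate F4. F4 is displaced at C1 by 14 with Cs2CO3 in acetone at rt; the quaternary epoxide carbon next to it is not open to attack.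

**Step 2.** In DMSO the lithium alkoxides are strongly basic and nucleophilic. Partial loss of the triisopropylsilyl cap or oligomerisation of the epoxide by alkoxide could lower the return. The fallback sets out from 4 and returns at 6. Compound 4 is closed with K2CO3 in MeOH, and 5 is isolated. Compound 5 is opened under the conditions of step 1 with the lithium acetylide of ethynyltrimethylsilane and BF3·OEt2 to give (4R)-1-(triisopropylsilyl)-7-(trimethylsilyl)hepta-1,6-diyn-4-ol F5. The trimethylsilyl group alone is then removed with K2CO3 in MeOH to give 6.

## Further compounds

F1 | step 4 | ethyl (2E,5R)-5-[(tert-butyldimethylsilyl)oxy]-3-methyl-8-(triisopropylsilyl)oct-2-en-7-ynoate | CCOC(=O)/C=C(C)/C[C@@H](O[Si](C)(C)C(C)(C)C)CC#C[Si](C(C)C)(C(C)C)C(C)C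
F2 | step 6 | (2E,5S)-1-[(tert-butyldiphenylsilyl)oxy]-3-methyloct-2-en-7-yn-5-ol | CC(C)(C)[Si](OC/C=C(C)/C[C@@H](O)CC#C)(c1ccccc1)c1ccccc1
F3 | step 6 | (5R)-5-{(2E)-4-[(tert-butyldiphenylsilyl)oxy]-2-methylbut-2-en-1-yl}-3-methylideneoxolan-2-one | C=C1C[C@@H](C/C(C)=C/CO[Si](c2ccccc2)(c2ccccc2)C(C)(C)C)OC1=O
F4 | step 8 | [(2R,3R)-3-methyl-3-{[(2S)-4-methylidene-5-oxooxolan-2-yl]methyl}oxiran-2-yl]methyl 3-nitrobenzenesulfonate | C=C1C[C@@H](C[C@@]2(C)O[C@@H]2COS(=O)(=O)c2cccc([N+](=O)[O-])c2)OC1=O
F5 | step 2 | (4R)-1-(triisopropylsilyl)-7-(trimethylsilyl)hepta-1,6-diyn-4-ol | C[Si](C)(C)C#CC[C@@H](O)CC#C[Si](C(C)C)(C(C)C)C(C)C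
A1 | alternative 1 | 8-methoxy-7-({(2R,3R)-3-methyl-3-[(2R)-oxiran-2-ylmethyl]oxiran-2-yl}methoxy)-2H-chromen-2-one | C1[C@@H](C[C@@]2(C)O[C@@H]2COc2ccc3ccc(=O)oc3c2OC)O1
A2 | alternative 1 | diethyl [(5R)-5-{[(2R,3R)-3-{[(8-methoxy-2-oxo-2H-chromen-7-yl)oxy]methyl}-2-methyloxiran-2-yl]methyl}-2-oxooxolan-3-yl]phosphonate (both epimers at the phosphorus-bearing carbon) | CCOP(=O)(OCC)C1C[C@@H](C[C@@]2(C)O[C@@H]2COc2ccc3ccc(=O)oc3c2OC)OC1=O
A3 | alternative 2 | 2-methoxy-3-{[(2E)-3-methyl-4-[(2R)-4-methylidene-5-oxooxolan-2-yl]but-2-en-1-yl]oxy}phenyl prop-2-ynoate | C#CC(=O)Oc1cccc(OC/C=C(C)/C[C@@H]2CC(=C)C(=O)O2)c1OC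
A4 | alternative 2 | 8-methoxy-7-{[(2E)-3-methyl-4-[(2R)-4-methylidene-5-oxooxolan-2-yl]but-2-en-1-yl]oxy}-2H-chromen-2-one | C=C1C[C@@H](C/C(C)=C/COc2ccc3ccc(=O)oc3c2OC)OC1=O
A5 | alternative 3 | (2S)-2-[(2E)-4-{[tert-butyl(dimethyl)silyl]oxy}-2-methylbut-2-en-1-yl]cyclobutan-1-one | O=C1CC[C@H]1C/C(C)=C/CO[Si](C)(C)C(C)(C)C
A6 | alternative 3 | (5S)-5-[(2E)-4-{[tert-butyl(dimethyl)silyl]oxy}-2-methylbut-2-en-1-yl]oxolan-2-one | O=C1CC[C@@H](C/C(C)=C/CO[Si](C)(C)C(C)(C)C)O1
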